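**Plan**

- Retrosynthetic cuts: the C3–O ester bond (dienoic acid plus trienone alcohol); then, with the C8 ketone and C7 isopropylidene taken back to a C8 carbinol and C7 isopropenyl group, the C7–C8 bond of ring B; then C9=C10 (olefination of a ring-A ketone), C5–C6 (prenyl), C5–CH3 and C4–CH3, back to a quinone monoketal. The acid is cut at its C2′=C3′ bond to (S)-2-methylbutanal.
- Enabling feature: C6, C7 and C11–C13 form an intact prenyl group on the quaternary C5, and C8 is the formyl carbon of a dienal C8(=O)–C9=C10–C1=C2 attached at C10. Ring B (C5–C10) can therefore close by a type-I carbonyl-ene reaction that joins C7 to C8.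
- Forward order: ring A is the ring of the starting dienone and receives the C4 methyl, the C5 methyl, the prenyl group and then C9–C8. Ring B closes second. Oxidation and alkene isomerisation give the cross-conjugated dienone, and the side chain is attached last by esterification.
- Stereochemistry: C4 from a chiral copper catalyst; C5 by enolate alkylation anti to the C4 methyl; C3 by hydride delivery anti to both methyls; C6′ from (S)-2-methylbutan-1-ol; 2′E,4′E from the phosphonate olefination. C7 and C8 of the ene product are temporary.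

Key step: step 10

**Remarks**

- Atom numbers are those of the eremophilane skeleton of the target: ring A is C1–C5 and C10, ring B is C5–C10, methyls sit on C4 and C5, C11–C13 on C7, and the ester oxygen on C3.
- Assumption: the (S,R,R)-phosphoramidite is taken to send methyl to the same enone face as in simple cyclohexenone, which corresponds to the 5R product of step 1; if the sense is opposite, the (R,S,S)-ligand is used.
- The compounds that carry the exocyclic C9=C10 bond before ring closure are E/Z mixtures; each is named and drawn as its expected major E isomer.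

**Route**

Step 1
Reactants: 1 4,4-dimethoxycyclohexa-2,5-dien-1-one
Product: 2 (5R)-4,4-dimethoxy-5-methylcyclohex-2-en-1-one
Conditions: Me2Zn (1.5 equiv), Cu(OTf)2 (2 mol %), (S,R,R)-BINOL/bis(1-phenylethyl)amine phosphoramidite (4 mol %), toluene, −25 °C; aq. NH4Cl
Reagents that add atoms: dimethylzinc, C[Zn]C
Why: Copper–phosphoramidite-catalysed asymmetric conjugate addition of a dialkylzinc, a reaction established for cyclohexadienone monoketals, desymmetrises 1 by methyl transfer to one enantiotopic enone face and so sets the methyl-bearing centre (C4 of the target) under ligand control.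

Step 2
Reactants: 2 (5R)-4,4-dimethoxy-5-methylcyclohex-2-en-1-one
Product: 4 (5R,6RS)-4,4-dimethoxy-5,6-dimethylcyclohex-2-en-1-one, via lithium enolate 3 (not isolated)
Conditions: LDA (1.05 equiv), THF, −78 °C; MeI, −78 → −20 °C
Reagents that add atoms: iodomethane, CI
Why: Kinetic enolate alkylation works here because 2 has no γ-hydrogen (that carbon is the ketal), so LDA can only form the cross-conjugated α′-enolate 3, which is C-methylated; the new centre is re-enolised in step 3 and its configuration does not matter.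

Step 3
Reactants: 4 (5R,6RS)-4,4-dimethoxy-5,6-dimethylcyclohex-2-en-1-one; 5 1-bromo-3-methylbut-2-ene
Product: 7 (5R,6R)-4,4-dimethoxy-5,6-dimethyl-6-(3-methylbut-2-en-1-yl)cyclohex-2-en-1-one, via lithium enolate 6 (not isolated)
Conditions: LDA (1.1 equiv), THF, −78 → 0 °C; DMPU, 5, −78 → 0 °C
Reagents that add atoms: none
Why: A second kinetic enolate alkylation, in which the fully substituted enolate 6 should take up the reactive allylic bromide at carbon on the face anti to the neighbouring methyl group (the usual outcome for 2,3-dimethylcyclohexanone-type enolates), creates the quaternary C5 with its methyl cis to the C4 methyl.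

Step 4
Reactants: 7 (5R,6R)-4,4-dimethoxy-5,6-dimethyl-6-(3-methylbut-2-en-1-yl)cyclohex-2-en-1-one; 8 ethyl 2-(trimethylsilyl)acetate
Product: 10 ethyl (2E)-2-[(5R,6R)-4,4-dimethoxy-5,6-dimethyl-6-(3-methylbut-2-en-1-yl)cyclohex-2-en-1-ylidene]acetate, via lithiated silyl ester 9 (not isolated)
Conditions: 8 (1.5 equiv), LDA (1.5 equiv), THF, −78 °C; then 7, −78 → 0 °C
Reagents that add atoms: none
Why: In this Peterson olefination the small lithium enolate 9 should add 1,2 at low temperature to the non-enolisable but hindered ketone, where a phosphonate anion would be sluggish, and the β-oxidosilane collapses to the exocyclic enoate, with the E isomer (ester away from the quaternary carbon) expected to dominate and the minor Z isomer carried along because both geometries serve in step 10.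

Step 5
Reactants: 10 ethyl (2E)-2-[(5R,6R)-4,4-dimethoxy-5,6-dimethyl-6-(3-methylbut-2-en-1-yl)cyclohex-2-en-1-ylidene]acetate
Product: 11 ethyl (2E)-2-[(5R,6R)-5,6-dimethyl-6-(3-methylbut-2-en-1-yl)-4-oxocyclohex-2-en-1-ylidene]acetate
Conditions: aq. oxalic acid on SiO2, CH2Cl2, 0 °C → rt, short contact
Reagents that add atoms: water, O
Why: Mild acid hydrolysis of the allylic dimethyl ketal (ketal deprotection) unmasks the C3 ketone without touching the ester or the prenyl group, and the brief cold exposure is meant to keep the now enolisable C4 centre from epimerising.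

Step 6
Reactants: 11 ethyl (2E)-2-[(5R,6R)-5,6-dimethyl-6-(3-methylbut-2-en-1-yl)-4-oxocyclohex-2-en-1-ylidene]acetate
Product: 12 ethyl (2E)-2-[(4S,5R,6R)-4-hydroxy-5,6-dimethyl-6-(3-methylbut-2-en-1-yl)cyclohex-2-en-1-ylidene]acetate
Conditions: NaBH4, CeCl3·7H2O, MeOH, −78 °C
Reagents that add atoms: none
Why: Luche reduction gives 1,2-reduction of the cross-conjugated enone and leaves the ester alone, and hydride should arrive on the ring face opposite the two cis methyl groups at C4 and C5 (the face carrying only C4–H and the C5 methylene), which places the C3 hydroxyl cis to the C4 methyl (3S).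

Step 7
Reactants: 12 ethyl (2E)-2-[(4S,5R,6R)-4-hydroxy-5,6-dimethyl-6-(3-methylbut-2-en-1-yl)cyclohex-2-en-1-ylidene]acetate
Product: 13 ethyl (2E)-2-[(4S,5R,6R)-4-[(tert-butyldimethylsilyl)oxy]-5,6-dimethyl-6-(3-methylbut-2-en-1-yl)cyclohex-2-en-1-ylidene]acetate
Conditions: TBSOTf, 2,6-lutidine, CH2Cl2, −78 → 0 °C
Reagents that add atoms: tert-butyldimethylsilyl trifluoromethanesulfonate, CC(C)(C)[Si](C)(C)OS(=O)(=O)C(F)(F)F
Why: Silyl ether protection of the hindered secondary allylic alcohol with the silyl triflate and a hindered base gives an ether that should survive hydride, MnO2, the aluminium Lewis acid and DBU.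

Step 8
Reactants: 13 ethyl (2E)-2-[(4S,5R,6R)-4-[(tert-butyldimethylsilyl)oxy]-5,6-dimethyl-6-(3-methylbut-2-en-1-yl)cyclohex-2-en-1-ylidene]acetate
Product: 14 (2E)-2-[(4S,5R,6R)-4-[(tert-butyldimethylsilyl)oxy]-5,6-dimethyl-6-(3-methylbut-2-en-1-yl)cyclohex-2-en-1-ylidene]ethan-1-ol
Conditions: DIBAL-H (2.5 equiv), CH2Cl2, −78 °C; aq. Rochelle salt
Reagents that add atoms: none
Why: DIBAL-H reduction of a conjugated ester proceeds 1,2 to the allylic alcohol at −78 °C and leaves the silyl ether and the other alkenes untouched.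

Step 9
Reactants: 14 (2E)-2-[(4S,5R,6R)-4-[(tert-butyldimethylsilyl)oxy]-5,6-dimethyl-6-(3-methylbut-2-en-1-yl)cyclohex-2-en-1-ylidene]ethan-1-ol
Product: 15 (2E)-2-[(4S,5R,6R)-4-[(tert-butyldimethylsilyl)oxy]-5,6-dimethyl-6-(3-methylbut-2-en-1-yl)cyclohex-2-en-1-ylidene]acetaldehyde
Conditions: activated MnO2 (excess), CH2Cl2, rt
Reagents that add atoms: none
Why: Allylic alcohol oxidation with activated MnO2 stops at the aldehyde, is neutral, and does not affect the silyl ether or the isolated prenyl alkene.

Step 10
Reactants: 15 (2E)-2-[(4S,5R,6R)-4-[(tert-butyldimethylsilyl)oxy]-5,6-dimethyl-6-(3-methylbut-2-en-1-yl)cyclohex-2-en-1-ylidene]acetaldehyde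
Product: 17 (3S,4R,5R,7S,8R)-3-[(tert-butyldimethylsilyl)oxy]eremophila-1,9,11-trien-8-ol, via (Z)-dienal 16 (not isolated)
Conditions: Me2AlCl (2.2 equiv, hexanes), CH2Cl2, −78 → 0 °C; cold aq. Rochelle salt
Reagents that add atoms: none
Why: Me2AlCl binds the formyl oxygen and makes the dienal an O-aluminated oxypentadienyl cation; in the Z isomer 16, whose formyl group lies syn to C5, the less substituted prenyl carbon C7 bonds to C8 while a hydrogen of a prenyl methyl group passes to oxygen through a six-membered chair, either in concert (type-I carbonyl-ene) or by way of a tertiary Prins cation that lives only long enough to lose that proton. The closest known reactions are the Lewis-acid cyclisation of citronellal to isopulegol and the ene cyclisation of neral to isopiperitenol, in which an enal is the enophile and only the Z geometry can close. Ring B closes as a six-membered ring in a mode that is exo at both reacting π bonds (the carbonyl oxygen and the CMe2 terminus end up outside the new ring), with C9=C10 already inside it. The new C8 and C7 centres come from the chair, in which O–Al and the developing isopropenyl group are pseudo-equatorial and hence trans and C7 is set trans to the axial C5 methyl by the quaternary centre, but both are erased in steps 11 and 12, so every diastereomer converges. The step needs 1,2-attack at C8 instead of attack at the cation termini and needs the major E isomer 15 to react through 16: the two-atom link from C5 brings C7 to C8 only in 16 and only in a strain-free chair, whereas attack at C10 would make a four-membered ring and attack at C2 a bridged bicyclo[2.2.2]octene, and 15 is expected to feed 16 by rotation about the weakened C9–C10 bond of the aluminium-bound cation or of its reversible chloride adduct. Me2AlCl also takes up the transferred proton as methane, so the acid-labile dienylic alcohol is held as its aluminium alkoxide until the cold quench.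

Step 11
Reactants: 17 (3S,4R,5R,7S,8R)-3-[(tert-butyldimethylsilyl)oxy]eremophila-1,9,11-trien-8-ol
Product: 18 (3S,4R,5R,7S)-3-[(tert-butyldimethylsilyl)oxy]eremophila-1,9,11-trien-8-one
Conditions: Dess–Martin periodinane, NaHCO3, CH2Cl2, 0 °C → rt
Reagents that add atoms: none
Why: Dess–Martin oxidation under bicarbonate buffer should convert the acid-sensitive dienylic alcohol into the conjugated ketone without ionising it, and it removes the temporary C8 stereocentre.

Step 12
Reactants: 18 (3S,4R,5R,7S)-3-[(tert-butyldimethylsilyl)oxy]eremophila-1,9,11-trien-8-one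
Product: 19 (3S,4R,5R)-3-[(tert-butyldimethylsilyl)oxy]eremophila-1,7(11),9-trien-8-one
Conditions: DBU (0.3 equiv), CH2Cl2, rt
Reagents that add atoms: none
Why: In this base-mediated alkene isomerisation into conjugation DBU removes the doubly activated C7 hydrogen (α to the ketone and allylic) and reprotonation of the dienolate at the terminal carbon gives the tetrasubstituted isopropylidene, the thermodynamic isomer, which erases the C7 stereocentre.

Step 13
Reactants: 19 (3S,4R,5R)-3-[(tert-butyldimethylsilyl)oxy]eremophila-1,7(11),9-trien-8-one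
Product: 20 (3S,4R,5R)-3-hydroxyeremophila-1,7(11),9-trien-8-one
Conditions: HF·pyridine, pyridine, THF, 0 °C → rt
Reagents that add atoms: none
Why: Fluoride-mediated silyl ether cleavage under buffered, weakly acidic conditions frees the C3 alcohol without a base that could enolise the dienone through its vinylogous positions.

Step 14
Reactants: 21 (S)-2-methylbutan-1-ol
Product: 22 (S)-2-methylbutanal
Conditions: TEMPO (10 mol %), PhI(OAc)2 (1.1 equiv), CH2Cl2, 0 °C → rt; washed, dried and used as a solution
Reagents that add atoms: none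
Why: TEMPO/hypervalent-iodine oxidation of a primary alcohol is neutral and stops at the aldehyde, so the α-stereocentre of the volatile aldehyde is not exposed to base.

Step 15
Reactants: 22 (S)-2-methylbutanal; 23 ethyl (2E)-4-(diethoxyphosphoryl)but-2-enoate
Product: 25 ethyl (2E,4E,6S)-6-methylocta-2,4-dienoate, via lithiated phosphonate 24 (not isolated)
Conditions: 23, LiHMDS, THF, −78 °C; then 22, −78 → 0 °C
Reagents that add atoms: none
Why: The vinylogous Horner–Wadsworth–Emmons olefination with the preformed stabilised anion 24 should give the 2E,4E-dienoate under the usual thermodynamic control, and the weakly basic anion at low temperature should not enolise the α-branched aldehyde, so C6 stays S.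

Step 16
Reactants: 25 ethyl (2E,4E,6S)-6-methylocta-2,4-dienoate
Product: 26 (2E,4E,6S)-6-methylocta-2,4-dienoic acid
Conditions: LiOH, THF–MeOH–H2O, rt; then 1 M HCl
Reagents that add atoms: lithium hydroxide, [Li+].[OH-]
Why: Ester saponification with aqueous lithium hydroxide at room temperature hydrolyses the ethyl ester without moving the diene out of conjugation or touching the remote C6 centre.

Step 17
Reactants: 20 (3S,4R,5R)-3-hydroxyeremophila-1,7(11),9-trien-8-one; 26 (2E,4E,6S)-6-methylocta-2,4-dienoic acid
Product: 28 (1R,2S,8aR)-1,8a-dimethyl-6-oxo-7-(propan-2-ylidene)-1,2,6,7,8,8a-hexahydronaphthalen-2-yl (2E,4E,6S)-6-methylocta-2,4-dienoate, via mixed anhydride 27 (not isolated)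
Conditions: 26, 2,4,6-trichlorobenzoyl chloride, Et3N, THF, rt; then 20, DMAP, toluene, rt
Reagents that add atoms: none
Why: In the Yamaguchi esterification DMAP attacks the mixed anhydride 27 at the less hindered dienoyl carbonyl and the acylpyridinium formed acylates the hindered secondary allylic alcohol with retention at C3, which completes the target.

**Compound list**

1 | 4,4-dimethoxycyclohexa-2,5-dien-1-one | COC1(OC)C=CC(=O)C=C1 | starting material
2 | (5R)-4,4-dimethoxy-5-methylcyclohex-2-en-1-one | O=C1C=CC(OC)(OC)[C@H](C)C1 | intermediate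
3 | lithium (3R)-4,4-dimethoxy-3-methylcyclohexa-1,5-dien-1-olate (α′-enolate of 2, formed in situ) | [Li]OC1=C[C@@H](C)C(OC)(OC)C=C1 | intermediate
4 | (5R,6RS)-4,4-dimethoxy-5,6-dimethylcyclohex-2-en-1-one (both C6 epimers) | O=C1C=CC(OC)(OC)[C@H](C)C1C | intermediate
5 | 1-bromo-3-methylbut-2-ene (prenyl bromide) | CC(C)=CCBr | starting material
6 | lithium (3R)-4,4-dimethoxy-2,3-dimethylcyclohexa-1,5-dien-1-olate (enolate of 4, formed in situ) | [Li]OC1=C(C)[C@@H](C)C(OC)(OC)C=C1 | intermediate
7 | (5R,6R)-4,4-dimethoxy-5,6-dimethyl-6-(3-methylbut-2-en-1-yl)cyclohex-2-en-1-one | O=C1C=CC(OC)(OC)[C@H](C)[C@@]1(C)CC=C(C)C | intermediate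
8 | ethyl 2-(trimethylsilyl)acetate | CCOC(=O)C[Si](C)(C)C | starting material
9 | lithium enolate of 8, ethyl lithio(trimethylsilyl)acetate (formed in situ) | CCOC(O[Li])=C[Si](C)(C)C | intermediate
10 | ethyl (2E)-2-[(5R,6R)-4,4-dimethoxy-5,6-dimethyl-6-(3-methylbut-2-en-1-yl)cyclohex-2-en-1-ylidene]acetate (minor 2Z isomer carried along) | CCOC(=O)/C=C1\C=CC(OC)(OC)[C@H](C)[C@@]1(C)CC=C(C)C | intermediate
11 | ethyl (2E)-2-[(5R,6R)-5,6-dimethyl-6-(3-methylbut-2-en-1-yl)-4-oxocyclohex-2-en-1-ylidene]acetate | CCOC(=O)/C=C1\C=CC(=O)[C@H](C)[C@@]1(C)CC=C(C)C | intermediate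
12 | ethyl (2E)-2-[(4S,5R,6R)-4-hydroxy-5,6-dimethyl-6-(3-methylbut-2-en-1-yl)cyclohex-2-en-1-ylidene]acetate | CCOC(=O)/C=C1\C=C[C@H](O)[C@H](C)[C@@]1(C)CC=C(C)C | intermediate
13 | ethyl (2E)-2-[(4S,5R,6R)-4-[(tert-butyldimethylsilyl)oxy]-5,6-dimethyl-6-(3-methylbut-2-en-1-yl)cyclohex-2-en-1-ylidene]acetate | CCOC(=O)/C=C1\C=C[C@H](O[Si](C)(C)C(C)(C)C)[C@H](C)[C@@]1(C)CC=C(C)C | intermediate
14 | (2E)-2-[(4S,5R,6R)-4-[(tert-butyldimethylsilyl)oxy]-5,6-dimethyl-6-(3-methylbut-2-en-1-yl)cyclohex-2-en-1-ylidene]ethan-1-ol | OC/C=C1\C=C[C@H](O[Si](C)(C)C(C)(C)C)[C@H](C)[C@@]1(C)CC=C(C)C | intermediate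
15 | (2E)-2-[(4S,5R,6R)-4-[(tert-butyldimethylsilyl)oxy]-5,6-dimethyl-6-(3-methylbut-2-en-1-yl)cyclohex-2-en-1-ylidene]acetaldehyde (formyl anti to C5) | O=C/C=C1\C=C[C@H](O[Si](C)(C)C(C)(C)C)[C@H](C)[C@@]1(C)CC=C(C)C | intermediate
16 | (2Z)-2-[(4S,5R,6R)-4-[(tert-butyldimethylsilyl)oxy]-5,6-dimethyl-6-(3-methylbut-2-en-1-yl)cyclohex-2-en-1-ylidene]acetaldehyde (formyl syn to C5; reactive isomer, formed in situ) | O=C/C=C1/C=C[C@H](O[Si](C)(C)C(C)(C)C)[C@H](C)[C@@]1(C)CC=C(C)C | intermediate
17 | (3S,4R,5R,7S,8R)-3-[(tert-butyldimethylsilyl)oxy]eremophila-1,9,11-trien-8-ol; (2R,3S,4aR,5R,6S)-6-[(tert-butyldimethylsilyl)oxy]-4a,5-dimethyl-3-(prop-1-en-2-yl)-2,3,4,4a,5,6-hexahydronaphthalen-2-ol | CC(C)(C)[Si](C)(C)O[C@H]1C=CC2=C[C@@H](O)[C@H](C(C)=C)C[C@]2(C)[C@H]1C | intermediate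
18 | (3S,4R,5R,7S)-3-[(tert-butyldimethylsilyl)oxy]eremophila-1,9,11-trien-8-one | CC(C)(C)[Si](C)(C)O[C@H]1C=CC2=CC(=O)[C@H](C(C)=C)C[C@]2(C)[C@H]1C | intermediate
19 | (3S,4R,5R)-3-[(tert-butyldimethylsilyl)oxy]eremophila-1,7(11),9-trien-8-one | CC(C)(C)[Si](C)(C)O[C@H]1C=CC2=CC(=O)C(=C(C)C)C[C@]2(C)[C@H]1C | intermediate
20 | (3S,4R,5R)-3-hydroxyeremophila-1,7(11),9-trien-8-one; (4aR,5R,6S)-6-hydroxy-4a,5-dimethyl-3-(propan-2-ylidene)-4,4a,5,6-tetrahydronaphthalen-2(3H)-one | O[C@H]1C=CC2=CC(=O)C(=C(C)C)C[C@]2(C)[C@H]1C | intermediate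
21 | (S)-2-methylbutan-1-ol | CC[C@H](C)CO | starting material
22 | (S)-2-methylbutanal | CC[C@H](C)C=O | intermediate
23 | ethyl (2E)-4-(diethoxyphosphoryl)but-2-enoate (triethyl 4-phosphonocrotonate) | CCOC(=O)/C=C/CP(=O)(OCC)OCC | starting material
24 | lithium salt of 23, lithiated at the carbon next to phosphorus (formed in situ) | CCOC(=O)/C=C/C([Li])P(=O)(OCC)OCC | intermediate
25 | ethyl (2E,4E,6S)-6-methylocta-2,4-dienoate | CC[C@H](C)/C=C/C=C/C(=O)OCC | intermediate
26 | (2E,4E,6S)-6-methylocta-2,4-dienoic acid | CC[C@H](C)/C=C/C=C/C(=O)O | intermediate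
27 | (2E,4E,6S)-6-methylocta-2,4-dienoic 2,4,6-trichlorobenzoic anhydride (formed in situ) | CC[C@H](C)/C=C/C=C/C(=O)OC(=O)c1c(Cl)cc(Cl)cc1Cl | intermediate
28 | (1R,2S,8aR)-1,8a-dimethyl-6-oxo-7-(propan-2-ylidene)-1,2,6,7,8,8a-hexahydronaphthalen-2-yl (2E,4E,6S)-6-methylocta-2,4-dienoate (CNP0215744.1) | CC[C@H](C)/C=C/C=C/C(=O)O[C@H]1C=CC2=CC(=O)C(=C(C)C)C[C@]2(C)[C@H]1C | target

**Step count**

Total steps: 17. Longest linear sequence: 14 steps (steps 1–13 and 17). The side-chain acid takes 3 steps (14–16).

**Steps most likely to fail**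

Step 10. The major E-dienal may not rotate into the Z form fast enough under the Lewis acid. While it waits it can be lost to methyl transfer from aluminium to the formyl carbon, to conjugate cation cyclisation at C2, or to hydride transfer from the product alkoxide to unreacted aldehyde. The fallback separates the geometric isomerisation from the ring closure and sets out from silyl ether ester 13. Triplet-sensitised photoisomerisation (thioxanthone, 405 nm, MeCN) should enrich the Z ester, which is twisted out of conjugation by allylic strain against C5 and is therefore the poorer energy acceptor. Chromatography with recycling of the E ester gives ethyl (2Z)-2-[(4S,5R,6R)-4-[(tert-butyldimethylsilyl)oxy]-5,6-dimethyl-6-(3-methylbut-2-en-1-yl)cyclohex-2-en-1-ylidene]acetate F1. DIBAL-H reduction gives (2Z)-2-[(4S,5R,6R)-4-[(tert-butyldimethylsilyl)oxy]-5,6-dimethyl-6-(3-methylbut-2-en-1-yl)cyclohex-2-en-1-ylidene]ethan-1-ol F2, and MnO2 oxidation comes back to the route at 16, now as an isolated compound. It is then cyclised with Me2AlCl at −78 °C, where no E-to-Z traffic is needed.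

Step 6. Hydride delivery to C3 may show poor or reversed facial selectivity (attack from the methyl-bearing face), which would give the 3,4-trans alcohol. The fallback corrects C3 by inversion instead of relying on the hydride face and sets out from ketone 11. If the same reduction gives mainly the epimer, ethyl (2E)-2-[(4R,5R,6R)-4-hydroxy-5,6-dimethyl-6-(3-methylbut-2-en-1-yl)cyclohex-2-en-1-ylidene]acetate F3, a Mitsunobu reaction (4-nitrobenzoic acid, PPh3, DIAD, THF) inverts the carbinol to ethyl (2E)-2-[(4S,5R,6R)-5,6-dimethyl-6-(3-methylbut-2-en-1-yl)-4-[(4-nitrobenzoyl)oxy]cyclohex-2-en-1-ylidene]acetate F4. Ethanolysis (K2CO3, EtOH) then returns to the route at 12.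

Step 3. The alkylation that creates the quaternary C5 may have insufficient facial selectivity, because the pseudo-axial ketal methoxy group can shield the face anti to the C4 methyl; O-alkylation may also compete. The fallback moves stereocontrol to a catalyst and sets out from 4. Enolisation (LiHMDS, TMEDA) and O-acylation with allyl chloroformate give allyl (3R)-4,4-dimethoxy-2,3-dimethylcyclohexa-1,5-dien-1-yl carbonate F5. Palladium-catalysed decarboxylative allylic alkylation with the PHOX ligand enantiomer that reinforces anti delivery gives (5R,6R)-4,4-dimethoxy-5,6-dimethyl-6-(prop-2-en-1-yl)cyclohex-2-en-1-one F6. Cross-metathesis with 2-methylbut-2-ene (second-generation Ru–NHC catalyst) turns allyl into prenyl and comes back to the route at 7.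

Further compounds
F1 | step 10 | ethyl (2Z)-2-[(4S,5R,6R)-4-[(tert-butyldimethylsilyl)oxy]-5,6-dimethyl-6-(3-methylbut-2-en-1-yl)cyclohex-2-en-1-ylidene]acetate | CCOC(=O)/C=C1/C=C[C@H](O[Si](C)(C)C(C)(C)C)[C@H](C)[C@@]1(C)CC=C(C)C
F2 | step 10 | (2Z)-2-[(4S,5R,6R)-4-[(tert-butyldimethylsilyl)oxy]-5,6-dimethyl-6-(3-methylbut-2-en-1-yl)cyclohex-2-en-1-ylidene]ethan-1-ol | OC/C=C1/C=C[C@H](O[Si](C)(C)C(C)(C)C)[C@H](C)[C@@]1(C)CC=C(C)C
F3 | step 6 | ethyl (2E)-2-[(4R,5R,6R)-4-hydroxy-5,6-dimethyl-6-(3-methylbut-2-en-1-yl)cyclohex-2-en-1-ylidene]acetate | CCOC(=O)/C=C1\C=C[C@@H](O)[C@H](C)[C@@]1(C)CC=C(C)C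
F4 | step 6 | ethyl (2E)-2-[(4S,5R,6R)-5,6-dimethyl-6-(3-methylbut-2-en-1-yl)-4-[(4-nitrobenzoyl)oxy]cyclohex-2-en-1-ylidene]acetate | CCOC(=O)/C=C1\C=C[C@H](OC(=O)c2ccc(cc2)[N+](=O)[O-])[C@H](C)[C@@]1(C)CC=C(C)C
F5 | step 3 | allyl (3R)-4,4-dimethoxy-2,3-dimethylcyclohexa-1,5-dien-1-yl carbonate | C=CCOC(=O)OC1=C(C)[C@@H](C)C(OC)(OC)C=C1
F6 | step 3 | (5R,6R)-4,4-dimethoxy-5,6-dimethyl-6-(prop-2-en-1-yl)cyclohex-2-en-1-one | O=C1C=CC(OC)(OC)[C@H](C)[C@@]1(C)CC=C
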